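(The numbers of this flask are those of an exercise, and the outcome is calculated.)

A living end in this flask adds free monomer until it dies, so we reckon its length first.

free monomer 0.24 M; pre-initiator 12 mM; time 4.0 d

    free monomer + initiator → living end + monomer in chains (k1 = 0.084 L mol⁻¹ h⁻¹)
    free monomer + living end → monomer in chains + living end, rate k2*[living end]*[free monomer] (k2 = 1.2 L mol⁻¹ h⁻¹)
    pre-initiator → initiator (k3 = 0.029 h⁻¹)
    living end → dead end (k4 = 0.060 h⁻¹)

- average number of monomer units in a chain (chains begun, living or dead) at 4.0 d
- part of the free monomer that has reacted at 4.0 d

- the average divides the monomer in chains by the number of chains begun, living and dead together
- run time (flask): 4.0 d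

We turn the constants into times at the charge. One growth step takes 3.47 h and a living end lives 16.7 h on average, so the bench rule, the kinetic chain length, gives 4.80 units per living end. Adding the unit that begins the chain gives what we call the finished length, 5.80.

The rule counts finished chains at the charged [free monomer], but chains in this flask begin late. Pre-initiator takes 34.5 h on average and initiator, pseudo-first-order at the charged [free monomer], 49.6 h, together 84.1 h. We take the run time over that sum as the border of the rule, and here it is 1.14. Because this ratio lies near one, young chains are counted beside finished ones, so we expect dp under the finished length.

With [free monomer] held at its charge, these two first-order steps in series reckon to 8.01 mM of chains begun. At the finished length that would use 19.4% of the free monomer, so we commit to upper estimates of 5.80 for dp and 19.4% for c.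

The forecast goes lower than these estimates, to dp 4.7 and c 15%, holding that living ends “die off at a similar rate to their formation”.

The flask gives dp 4.71 and c 15.1%.

At 4.00 d the flask holds 84.9% of its free monomer, so growth over death of a living end has fallen from 4.80 to 4.08, and dp stands 1.09 under the finished length, with 0.00123 M of living end beside 0.00644 M of dead end. The neighbour charged with 0.060 M of free monomer has a finished length of 2.20 and reads dp 1.90.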